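**Retrosynthetic overview**

1. Target 22 ← hydrogenation ← cross-metathesis of allyl phthalide 6 with pentenyl spiroketal 20; 6 comes from an aryl aldehyde by asymmetric allylboration (C3) and carboxylative lactonization.
2. 20 ← 3-oxo spiroketal 17 (ketone removed by reduction and radical deoxygenation) ← diazoketone 16. The bond between the spiro carbon and the neighbouring CH2 of the methyl-bearing oxolane (ring B) is made by rhodium-carbenoid insertion into the acetal C–H of a 2-alkoxyoxolane (ring A, the chain-bearing ring), which closes ring B as an oxolan-3-one.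
3. Enabling feature: the spiro carbon carries both ring oxygens, so in mixed acetal 13 it is an anomeric C–H, doubly oxygen-activated and five atoms from the diazo carbon through the O–CH(CH3)–C(=O) tether taken from (S)-lactate. Insertion with retention turns the trans anomer into the 5R spiro centre (methyl and chain each trans to the oxygen of the other ring), which acid equilibration of a [4.4] spiroketal is not expected to single out.
4. Ring order: arene bought; ring A bought as (R)-5-(hydroxymethyl)oxolan-2-one and reduced to the lactol; phthalide lactone closed in step 2; ring B closed last within the spiroketal (step 10).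
5. Stereocentres: C3 by Brown allylboration, the chain-bearing carbinol carbon from the chiral-pool lactone, the methyl-bearing carbon from ethyl (S)-lactate, the acetal carbon by anomer separation with recycling (step 7), the spiro carbon from it by stereospecific C–H insertion.

Key step: step 10

Assumption: the trans and cis anomers of mixed acetal 12 are taken to be separable by chromatography (step 7) and not to interconvert under the basic or acid-free conditions of steps 8 to 10.

**Route**

Step 1
Reactants: 1 2-bromo-3,5-dimethoxybenzaldehyde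
Product: 3 (R)-1-(2-bromo-3,5-dimethoxyphenyl)but-3-en-1-ol, via borinate ester 2 (not isolated)
Conditions: (+)-Ipc2B(allyl) (from (−)-α-pinene), Et2O, −78 °C; then NaOH, H2O2, rt
Reagents that add atoms: (+)-B-allyldiisopinocampheylborane, C=CCB([C@H]1C[C@H]2C[C@H](C2(C)C)[C@@H]1C)[C@H]1C[C@H]2C[C@H](C2(C)C)[C@@H]1C
Why: Brown asymmetric allylboration through a closed chair (Zimmerman–Traxler) transition state, in which the isopinocampheyl groups derived from (−)-α-pinene direct allyl transfer to the Re face of the aryl aldehyde and so set the carbinol carbon (later C3) as R.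

Step 2
Reactants: 3 (R)-1-(2-bromo-3,5-dimethoxyphenyl)but-3-en-1-ol
Product: 6 (3R)-5,7-dimethoxy-3-(prop-2-en-1-yl)-2-benzofuran-1(3H)-one, via aryllithium alkoxide 4 (not isolated), via hydroxy acid 5 (not isolated)
Conditions: n-BuLi (2.2 equiv), THF, −78 °C; CO2 (g), −78 °C to rt; 2 M HCl, rt
Reagents that add atoms: carbon dioxide, O=C=O
Why: Bromine–lithium exchange on the lithium alkoxide, carboxylation of the aryllithium and acid-induced lactonization of the γ-hydroxy acid should give the phthalide without touching the carbinol centre, whose ionization is not expected because both methoxy groups are meta to it.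

Step 3
Reactants: 7 (5R)-5-(hydroxymethyl)oxolan-2-one
Product: 8 [(2R)-5-oxooxolan-2-yl]methyl 4-methylbenzenesulfonate
Conditions: TsCl, pyridine, CH2Cl2, 0 °C to rt
Reagents that add atoms: 4-methylbenzenesulfonyl chloride, Cc1ccc(cc1)S(Cl)(=O)=O
Why: Sulfonylation of the primary alcohol activates it for substitution and does not involve the stereocentre.

Step 4
Reactants: 8 [(2R)-5-oxooxolan-2-yl]methyl 4-methylbenzenesulfonate
Product: 9 (5S)-5-(pent-4-en-1-yl)oxolan-2-one
Conditions: but-3-enylmagnesium bromide (2.4 equiv), CuBr·SMe2 (1.2 equiv), THF, −45 to −20 °C; aq. NH4Cl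
Reagents that add atoms: but-3-enylmagnesium bromide, C=CCC[Mg]Br
Why: Substitution of a primary tosylate by a magnesium dialkylcuprate (Gilman-type coupling) should outrun addition to the lactone carbonyl at low temperature, and the stereocentre is untouched, its descriptor changing from R to S only through the change in substituent priority.

Step 5
Reactants: 9 (5S)-5-(pent-4-en-1-yl)oxolan-2-one
Product: 10 (5S)-5-(pent-4-en-1-yl)oxolan-2-ol (both C2 epimers)
Conditions: i-Bu2AlH (1.1 equiv), CH2Cl2, −78 °C; aq. potassium sodium tartrate (KNaC4H4O6)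
Reagents that add atoms: none
Why: Partial reduction of a γ-lactone with i-Bu2AlH at −78 °C stops at the tetrahedral aluminium hemiacetal, which gives the lactol on work-up.

Step 6
Reactants: 10 (5S)-5-(pent-4-en-1-yl)oxolan-2-ol; 11 ethyl (S)-lactate
Product: 12 ethyl (2S)-2-{[(5S)-5-(pent-4-en-1-yl)oxolan-2-yl]oxy}propanoate (both anomers)
Conditions: 11 (5 equiv), pyridinium p-toluenesulfonate (10 mol%), 4 Å molecular sieves, CH2Cl2, rt; Et3N quench, aq. NaHCO3 wash
Reagents that add atoms: none
Why: Acid-catalysed acetalization of the lactol with the secondary alcohol (Fischer-type glycosidation through the cyclic oxocarbenium ion, driven by excess 11 and removal of water) should give the mixed acetal as both anomers under thermodynamic control, without touching the lactate centre or the ring carbinol centre.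

Step 7
Reactants: 12 ethyl (2S)-2-{[(5S)-5-(pent-4-en-1-yl)oxolan-2-yl]oxy}propanoate (both anomers)
Product: 13 ethyl (2S)-2-{[(2S,5S)-5-(pent-4-en-1-yl)oxolan-2-yl]oxy}propanoate
Conditions: chromatography on Et3N-deactivated SiO2; cis-rich fractions: pyridinium p-toluenesulfonate (5 mol%), 4 Å molecular sieves, CH2Cl2, rt, then chromatography again (repeated)
Reagents that add atoms: none
Why: The anomers are diastereomers and should separate on base-washed silica, and acid-catalysed anomerization of the cis-rich fractions (acetal epimerization through the oxocarbenium ion) restores the equilibrium mixture for another pass, so that the acetal centre is set as 2S (alkoxy group trans to the pentenyl chain) by separation and recycling.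

Step 8
Reactants: 13 ethyl (2S)-2-{[(2S,5S)-5-(pent-4-en-1-yl)oxolan-2-yl]oxy}propanoate
Product: 14 potassium (2S)-2-{[(2S,5S)-5-(pent-4-en-1-yl)oxolan-2-yl]oxy}propanoate
Conditions: KOSiMe3 (1.1 equiv), THF, rt; evaporation
Reagents that add atoms: potassium trimethylsilanolate, C[Si](C)(C)[O-].[K+]
Why: Anhydrous ester cleavage with potassium trimethylsilanolate gives the carboxylate salt directly, so that the acid-labile acetal never meets a free carboxylic acid and the α-alkoxy centre is not enolized.

Step 9
Reactants: 14 potassium (2S)-2-{[(2S,5S)-5-(pent-4-en-1-yl)oxolan-2-yl]oxy}propanoate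
Product: 16 (3S)-1-diazo-3-{[(2S,5S)-5-(pent-4-en-1-yl)oxolan-2-yl]oxy}butan-2-one, via mixed carbonic anhydride 15 (not isolated)
Conditions: isobutyl chloroformate (1.05 equiv), THF, −15 °C; then CH2N2 (3 equiv, ethereal, freshly prepared), 0 °C to rt
Reagents that add atoms: diazomethane, C=[N+]=[N-]; isobutyl chloroformate, CC(C)COC(Cl)=O (its atoms stay only in 15)
Why: Acylation of diazomethane by a mixed carbonic anhydride (first stage of an Arndt–Eistert sequence) gives the α-diazoketone under base-free conditions that leave the acetal and the α-stereocentre intact.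

Step 10
Reactants: 16 (3S)-1-diazo-3-{[(2S,5S)-5-(pent-4-en-1-yl)oxolan-2-yl]oxy}butan-2-one
Product: 17 (2S,5R,7S)-2-methyl-7-(pent-4-en-1-yl)-1,6-dioxaspiro[4.4]nonan-3-one
Conditions: Rh2(OAc)4 (2 mol%), CH2Cl2, 40 °C, 16 added over 4 h (final 0.01 M); filtration through Et3N-deactivated silica, used at once
Reagents that add atoms: none
Why: Rh2(OAc)4 expels dinitrogen from 16 to give an electrophilic rhodium carbenoid, which inserts into the anomeric C–H bond of the 2-alkoxyoxolane through a five-membered, three-centre transition state with hydride-transfer character. The closest known reaction types are the dirhodium-catalysed 1,5-C–H insertion of α-alkoxy diazoketones next to an ether oxygen, which gives oxolan-3-ones, and carbene insertion into anomeric C–H bonds of glycosides with retention. Ring B closes by 1,5-insertion, the new bond joining the former diazo carbon (C4) to the acetal carbon, which becomes the spiro carbon C5. C5 is set by retention at the inserting C–H bond, so that the trans relation in 16 between the alkoxy oxygen and the pentenyl chain becomes the 5R configuration, while C2 comes unchanged from (S)-lactate and C7 from the lactone. The step needs site selectivity for the acetal C–H over attack on the ring-A oxygen (six-membered oxonium ylide) and over cyclopropanation of the remote alkene; this is secured by the double oxygen activation of that C–H, by the exo-anomeric conformation that holds it next to the carbenoid, by the electron-rich acetate ligands and by slow addition at high dilution.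

Step 11
Reactants: 17 (2S,5R,7S)-2-methyl-7-(pent-4-en-1-yl)-1,6-dioxaspiro[4.4]nonan-3-one
Product: 18 (2S,5R,7S)-2-methyl-7-(pent-4-en-1-yl)-1,6-dioxaspiro[4.4]nonan-3-ol (both C3 epimers)
Conditions: NaBH4, MeOH, −40 to −20 °C; aq. NH4Cl
Reagents that add atoms: none
Why: Hydride reduction of the ketone at low temperature should be faster than enolization, so that the β-alkoxy ketone does not open by a retro-oxa-Michael reaction and the spiro centre is kept, while the new carbinol centre may form as a mixture because it is removed in step 13.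

Step 12
Reactants: 18 (2S,5R,7S)-2-methyl-7-(pent-4-en-1-yl)-1,6-dioxaspiro[4.4]nonan-3-ol
Product: 19 O-[(2S,5R,7S)-2-methyl-7-(pent-4-en-1-yl)-1,6-dioxaspiro[4.4]nonan-3-yl] 1H-imidazole-1-carbothioate
Conditions: 1,1'-thiocarbonyldiimidazole (2 equiv), DMAP (0.2 equiv), THF, 60 °C
Reagents that add atoms: 1,1'-thiocarbonyldiimidazole, S=C(n1ccnc1)n1ccnc1
Why: Acylation of the secondary alcohol by thiocarbonyldiimidazole gives, under neutral conditions, the thiocarbonyl derivative needed for Barton–McCombie deoxygenation.

Step 13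
Reactants: 19 O-[(2S,5R,7S)-2-methyl-7-(pent-4-en-1-yl)-1,6-dioxaspiro[4.4]nonan-3-yl] 1H-imidazole-1-carbothioate
Product: 20 (2S,5R,7S)-2-methyl-7-(pent-4-en-1-yl)-1,6-dioxaspiro[4.4]nonane
Conditions: Bu3SnH (2 equiv), AIBN (0.2 equiv), toluene, 100 °C
Reagents that add atoms: none
Why: In the Barton–McCombie radical deoxygenation the stannyl radical adds to the thiocarbonyl sulfur, the secondary C–O bond fragments and the ring radical takes hydrogen from Bu3SnH faster than it can fragment or reach the remote alkene, and the neutral conditions keep the spiro centre.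

Step 14
Reactants: 20 (2S,5R,7S)-2-methyl-7-(pent-4-en-1-yl)-1,6-dioxaspiro[4.4]nonane; 6 (3R)-5,7-dimethoxy-3-(prop-2-en-1-yl)-2-benzofuran-1(3H)-one
Product: 21 (3R)-5,7-dimethoxy-3-{6-[(2S,5R,7S)-7-methyl-1,6-dioxaspiro[4.4]nonan-2-yl]hex-2-en-1-yl}-2-benzofuran-1(3H)-one (E and Z)
Conditions: 6 (3 equiv), second-generation Grubbs catalyst (5 mol%), CH2Cl2, 40 °C
Reagents that add atoms: none
Why: Olefin cross-metathesis between two unhindered terminal alkenes is driven by loss of ethene and by the excess of the cheaper partner 6, and the alkene geometry is of no consequence because the double bond is reduced in step 15.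

Step 15
Reactants: 21 (3R)-5,7-dimethoxy-3-{6-[(2S,5R,7S)-7-methyl-1,6-dioxaspiro[4.4]nonan-2-yl]hex-2-en-1-yl}-2-benzofuran-1(3H)-one
Product: 22 (3R)-5,7-dimethoxy-3-{6-[(2S,5R,7S)-7-methyl-1,6-dioxaspiro[4.4]nonan-2-yl]hexyl}-2-benzofuran-1(3H)-one
Conditions: H2 (1 atm), 10% Pd/C, K2CO3 (0.1 equiv), EtOAc, rt
Reagents that add atoms: none
Why: Heterogeneous hydrogenation saturates the disubstituted alkene, and the trace of K2CO3 should suppress acid-induced epimerization of the spiro centre and hydrogenolysis of the benzylic lactone C–O bond.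

**Compound list**

1 | 2-bromo-3,5-dimethoxybenzaldehyde | COc1cc(OC)c(Br)c(C=O)c1 | starting material
2 | (1R)-1-(2-bromo-3,5-dimethoxyphenyl)but-3-en-1-yl diisopinocampheylborinate | COc1cc(OC)c(Br)c(c1)[C@@H](CC=C)OB([C@H]1C[C@H]2C[C@H](C2(C)C)[C@@H]1C)[C@H]1C[C@H]2C[C@H](C2(C)C)[C@@H]1C | intermediate (not isolated)
3 | (R)-1-(2-bromo-3,5-dimethoxyphenyl)but-3-en-1-ol | COc1cc(OC)c(Br)c(c1)[C@@H](CC=C)O | intermediate
4 | lithium (1R)-1-(2-lithio-3,5-dimethoxyphenyl)but-3-en-1-olate | [Li]c1c(OC)cc(OC)cc1[C@@H](CC=C)O[Li] | intermediate (not isolated)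
5 | 2-[(1R)-1-hydroxybut-3-en-1-yl]-4,6-dimethoxybenzoic acid | COc1cc(OC)c(C(=O)O)c(c1)[C@@H](CC=C)O | intermediate (not isolated)
6 | (3R)-5,7-dimethoxy-3-(prop-2-en-1-yl)-2-benzofuran-1(3H)-one | COc1cc(OC)c2c(c1)[C@@H](CC=C)OC2=O | intermediate
7 | (5R)-5-(hydroxymethyl)oxolan-2-one | O=C1CC[C@H](CO)O1 | starting material
8 | [(2R)-5-oxooxolan-2-yl]methyl 4-methylbenzenesulfonate | O=C1CC[C@H](COS(=O)(=O)c2ccc(C)cc2)O1 | intermediate
9 | (5S)-5-(pent-4-en-1-yl)oxolan-2-one | O=C1CC[C@H](CCCC=C)O1 | intermediate
10 | (5S)-5-(pent-4-en-1-yl)oxolan-2-ol (both C2 epimers) | OC1CC[C@H](CCCC=C)O1 | intermediate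
11 | ethyl (S)-lactate | CCOC(=O)[C@H](C)O | starting material
12 | ethyl (2S)-2-{[(5S)-5-(pent-4-en-1-yl)oxolan-2-yl]oxy}propanoate (both anomers) | C=CCCC[C@H]1CCC(O[C@@H](C)C(=O)OCC)O1 | intermediate
13 | ethyl (2S)-2-{[(2S,5S)-5-(pent-4-en-1-yl)oxolan-2-yl]oxy}propanoate | C=CCCC[C@H]1CC[C@H](O[C@@H](C)C(=O)OCC)O1 | intermediate
14 | potassium (2S)-2-{[(2S,5S)-5-(pent-4-en-1-yl)oxolan-2-yl]oxy}propanoate | C=CCCC[C@H]1CC[C@H](O[C@@H](C)C(=O)[O-])O1.[K+] | intermediate
15 | (2S)-2-{[(2S,5S)-5-(pent-4-en-1-yl)oxolan-2-yl]oxy}propanoic 2-methylpropyl carbonic anhydride | C=CCCC[C@H]1CC[C@H](O[C@@H](C)C(=O)OC(=O)OCC(C)C)O1 | intermediate (not isolated)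
16 | (3S)-1-diazo-3-{[(2S,5S)-5-(pent-4-en-1-yl)oxolan-2-yl]oxy}butan-2-one | C=CCCC[C@H]1CC[C@H](O[C@@H](C)C(=O)C=[N+]=[N-])O1 | intermediate
17 | (2S,5R,7S)-2-methyl-7-(pent-4-en-1-yl)-1,6-dioxaspiro[4.4]nonan-3-one | C=CCCC[C@H]1CC[C@@]3(CC(=O)[C@H](C)O3)O1 | intermediate
18 | (2S,5R,7S)-2-methyl-7-(pent-4-en-1-yl)-1,6-dioxaspiro[4.4]nonan-3-ol (both C3 epimers) | C=CCCC[C@H]1CC[C@@]3(CC(O)[C@H](C)O3)O1 | intermediate
19 | O-[(2S,5R,7S)-2-methyl-7-(pent-4-en-1-yl)-1,6-dioxaspiro[4.4]nonan-3-yl] 1H-imidazole-1-carbothioate | C=CCCC[C@H]1CC[C@@]3(CC(OC(=S)n2ccnc2)[C@H](C)O3)O1 | intermediate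
20 | (2S,5R,7S)-2-methyl-7-(pent-4-en-1-yl)-1,6-dioxaspiro[4.4]nonane | C=CCCC[C@H]1CC[C@@]3(CC[C@H](C)O3)O1 | intermediate
21 | (3R)-5,7-dimethoxy-3-{6-[(2S,5R,7S)-7-methyl-1,6-dioxaspiro[4.4]nonan-2-yl]hex-2-en-1-yl}-2-benzofuran-1(3H)-one (E and Z) | COc1cc(OC)c2c(c1)[C@@H](CC=CCCC[C@H]1CC[C@@]3(CC[C@H](C)O3)O1)OC2=O | intermediate
22 | (3R)-5,7-dimethoxy-3-{6-[(2S,5R,7S)-7-methyl-1,6-dioxaspiro[4.4]nonan-2-yl]hexyl}-2-benzofuran-1(3H)-one | COc1cc(OC)c2c(c1)[C@@H](CCCCCC[C@H]1CC[C@@]3(CC[C@H](C)O3)O1)OC2=O | target

**Step count and risks**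

Total step count: 15. Longest linear sequence: 13 steps (steps 3 to 15, from 7 to 22).

The three steps most likely to fail:

1. Step 10. The carbenoid may be diverted into attack on the ring-A oxygen (six-membered oxonium ylide, then a 1,2-shift to a fused isomer), or a stepwise hydride transfer may erode retention at the spiro carbon. The fallback sets out from lactone 9 and returns at 20, bypassing steps 5 to 13. (S)-Butane-1,3-diol is iodinated selectively at the primary hydroxyl (I2, PPh3, imidazole, CH2Cl2, 0 °C) to (S)-4-iodobutan-2-ol F1 and silylated (TBSCl, imidazole, DMF) to tert-butyl{[(2S)-4-iodobutan-2-yl]oxy}dimethylsilane F2. Iodine–lithium exchange (t-BuLi, Et2O, −78 °C) and addition of the alkyllithium to 9 at −78 °C should give (2S,8S)-2-{[tert-butyl(dimethyl)silyl]oxy}-8-hydroxytridec-12-en-5-one F3. Camphorsulfonic acid in MeOH then removes the silyl group and closes both rings under thermodynamic control to 20 together with its spiro epimer (2S,5S,7S)-2-methyl-7-(pent-4-en-1-yl)-1,6-dioxaspiro[4.4]nonane F4. The two are separated by chromatography and F4 is re-equilibrated with the same acid.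

2. Step 7. The anomers may separate poorly, and acid-induced anomerization on silica during isolation may leave the trans anomer only in part, so that many recycling passes are needed. The fallback sets out from lactol 10 and returns at 13, bypassing steps 6 and 7. Ethyl (R)-lactate is converted with Tf2O and 2,6-lutidine (CH2Cl2, −78 °C) into ethyl (2R)-2-{[(trifluoromethyl)sulfonyl]oxy}propanoate F5. The sodium lactolate of 10 (NaH, THF, −40 to 0 °C) is then O-alkylated by F5 with inversion at the lactate carbon (anomeric O-alkylation, SN2). The anomer ratio is then fixed by the relative alkylation rates of the equilibrating lactolates and not by the acetal equilibrium, no acid is present, and 13 is purified on Et3N-deactivated silica.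

3. Step 4. The organomagnesium or organocopper species may add to the lactone carbonyl, and displacement of the tosylate may be incomplete. The fallback sets out from tosylate 8 and returns at 9. NaOMe in MeOH at 0 °C opens the lactone and the liberated alkoxide displaces the neighbouring tosylate (intramolecular Williamson reaction) to give methyl 3-[(2R)-oxiran-2-yl]propanoate F6. But-3-enylmagnesium bromide with a catalytic amount of CuI (THF, −40 °C) opens the epoxide at its terminal carbon to methyl (4S)-4-hydroxynon-8-enoate F7, which lactonizes to 9 with a trace of TsOH in CH2Cl2.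

**Further compounds**

F1 | step 10 | (S)-4-iodobutan-2-ol | C[C@H](O)CCI
F2 | step 10 | tert-butyl{[(2S)-4-iodobutan-2-yl]oxy}dimethylsilane | C[C@H](O[Si](C)(C)C(C)(C)C)CCI
F3 | step 10 | (2S,8S)-2-{[tert-butyl(dimethyl)silyl]oxy}-8-hydroxytridec-12-en-5-one | C=CCCC[C@H](O)CCC(=O)CC[C@H](C)O[Si](C)(C)C(C)(C)C
F4 | step 10 | (2S,5S,7S)-2-methyl-7-(pent-4-en-1-yl)-1,6-dioxaspiro[4.4]nonane | C=CCCC[C@H]1CC[C@]3(CC[C@H](C)O3)O1
F5 | step 7 | ethyl (2R)-2-{[(trifluoromethyl)sulfonyl]oxy}propanoate | CCOC(=O)[C@@H](C)OS(=O)(=O)C(F)(F)F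
F6 | step 4 | methyl 3-[(2R)-oxiran-2-yl]propanoate | COC(=O)CC[C@@H]1CO1
F7 | step 4 | methyl (4S)-4-hydroxynon-8-enoate | COC(=O)CC[C@@H](O)CCCC=C
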